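**The charge ratio.** The ratio to carry into the flask is X to Q as charged, 1.50, equal in gamma, beta, oak and birch, and you hold it against the knee in the curve of Q.

| flask | Q | X | D | remark | time |
|---|---|---|---|---|---|
| gamma | 0.064 M | 0.096 M | 0.056 M | run made earlier |  |
| beta | 0.064 M | 0.096 M | 0.12 M | run made earlier |  |
| oak | 0.064 M | 0.0960 M | 0.0770 M |  | 4.0 d |
| birch | 0.064 M | 0.0960 M | 0.150 M |  | 4.0 d |

| run | time / d | Q / % | Z / % |
|---|---|---|---|
| gamma | 0.625 | 25.5 | 60.8 |
| gamma | 1.25 | 24.5 | 50.8 |
| gamma | 2.08 | 23.8 | 40.2 |
| gamma | 2.50 | 22.1 | 38.5 |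
| gamma | 3.00 | 20.3 | 33.3 |
| gamma | 4.00 | 18.6 | 29.0 |
| beta | 0.333 | 30.6 | 63.1 |
| beta | 0.500 | 25.6 | 64.7 |
| beta | 0.833 | 23.7 | 58.6 |
| beta | 1.67 | 21.2 | 44.7 |
| beta | 2.50 | 19.1 | 39.4 |
| beta | 4.00 | 17.2 | 30.2 |

(scatter of a reading: 1 percentage point)

- the numbers in the tables scatter by 1 percentage point (one standard deviation)

* part of the Q that has reacted at the end, oak
* part of the Q that has reacted at the end, birch
* what raising the concentration of D from its lowest to its highest value here does to the part of the Q that has reacted (changes below 5 percentage points count as none) (it rises / no change / it falls)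

**Reading the knee.** In gamma, Q stands at 25.5 % of its charge by 0.625 d, and in beta at 25.6 % by 0.500 d; afterwards it creeps, and if X is what has gone by then, the gamma reading gives about 2.01 X per Q consumed. Taking X as the limiting reagent, I call the charge ratio over two, 75.0 %, the stall fraction: the part of the Q that the X charge can turn over at two X per Q.

**Two pairs.** Oak holds 1.38 times the D of gamma and birch 1.25 times that of beta, but each pair shares its stall fraction. By 4.00 d, gamma has crept 6.4 percentage points past the stall and beta 7.8 points, a gap smaller than the 5 points that counts. So I reckon 81.4 % reacted for oak and 82.8 % for birch, with no trend.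

**The forecast.** It gives 82 % for oak, 83 % for birch and no change, reading a balance where I read a stall: “D sets the speed of reaching the balance, not the late position”.

**The flasks.** Oak gives 80.8 % and birch 82.3 %, a change of 1.5 points, so no change, and the forecast stands.

    Q + X → G + Z (k = 5.33 M⁻¹ h⁻¹)
    X + G ⇌ E, settled at all times (K = 53800 M⁻¹)
    Z ⇌ L (K = 2.50, k = 0.0167 h⁻¹)
    G + D ⇌ J (K = 34.7 M⁻¹, k = 44.5 M⁻¹ h⁻¹)

**What ran.** In birch, the passing of Q + X into G + Z reached the midpoint of its turnover up to the asked time by 0.0649 d, whereas the passing of G + D into J had only 7.8 % of its own turnover behind it at 0.400 d. By 4.00 d birch held 0.499 % of its X free and stood 7.3 points past its stall fraction of 75.0 %, and a flask like birch but charged with 0.26 M of Q, whose stall fraction is 18.5 %, had 25.6 % reacted, 7.1 points past it.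

The readings are calculated with made-up constants, noise included.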